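The seven-membered ring is traced back to a six-membered one: C9 is excised from between C10 and C8, which leaves a cis-hydrindan-10-one whose four stereocentres (C1, C4, C5, C6) can be set on a rigid bicycle. The key step exploits the position of the C10 oxygen in the seven-membered ring, flanked by quaternary C1 and by the C8=C9 alkene: cyclopropanation of the C10=C8 silyl enol ether and oxidative cleavage of the shared C8–C10 bond insert C9 and deliver the C10 enone in one operation. Its precursor is the trimethylsilyl enol ether of the 8-methyl hydrindan-10-one carrying C4 and C6 silyl ethers.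

Key step: step 11

Remark on numbering and configuration: locants are those of the target (daucane = 4-isopropyl-1,8-dimethylbicyclo[5.3.0]decane; C1 angular carbon, C4 carbinol, C5 ring-fusion CH, seven-membered ring C1–C5–C6–C7–C8–C9–C10). The hydrindane (bicyclo[4.3.0]nonane) intermediates keep these locants and lack C9. β is the face of the C1 methyl. The target is (1R,4S,5S,6R,10R): H5, the C4 hydroxyl and the C10 ester are β, and the C6 ester is α, trans to H5.

Assumption: 7-methyl-1,4-dioxaspiro[4.5]decan-8-one (1) is taken as purchasable; otherwise it is one enolate methylation from 1,4-dioxaspiro[4.5]decan-8-one.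

Step 1
Reactants: 1 7-methyl-1,4-dioxaspiro[4.5]decan-8-one; 2 (R)-1-phenylethylamine; 3 4-methylpent-1-en-3-one
Product: 6 (R)-7-methyl-7-(4-methyl-3-oxopentyl)-1,4-dioxaspiro[4.5]decan-8-one, via ketimine 4 (not isolated), via alkylated ketimine 5 (not isolated)
Conditions: 2, TsOH (cat.), toluene, Dean–Stark, 110 °C; then 3, THF, 40 °C; then AcOH, H2O, 25 °C
Reagents that add atoms: 4-methylpent-1-en-3-one (3), C=CC(=O)C(C)C; water, O
Why: d'Angelo deracemising Michael addition: the more substituted secondary enamine tautomer of the chiral ketimine adds to the vinyl ketone through a compact aza-ene-like transition state on the enamine face remote from the phenyl group, which by the sense known for 2-methylcyclohexanone imines (the mirror-image amine gives the mirror-image quaternary centre) should set C1 as R, and aqueous acetic acid then hydrolyses the imine without opening the dioxolane.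

Step 2
Reactants: 6 (R)-7-methyl-7-(4-methyl-3-oxopentyl)-1,4-dioxaspiro[4.5]decan-8-one
Product: 8 (1R)-4-isopropyl-1-methylhydrind-4-ene-6,10-dione, via triketone 7 (not isolated)
Conditions: 1 M HCl, THF, 25 °C; then KOH, MeOH, 65 °C
Reagents that add atoms: water, O
Why: Acetal hydrolysis followed by a base-mediated intramolecular aldol condensation (five-membered ring formed in the enolexo mode): the bridged ketols available from the other enolates form reversibly and cannot dehydrate, whereas attack of C5 (α to the unmasked C6 ketone) on the isopropyl ketone can lose water, so the mixture should drain into the conjugated tetrasubstituted C4=C5 enone; C1 is quaternary and is not affected.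

Step 3
Reactants: 8 (1R)-4-isopropyl-1-methylhydrind-4-ene-6,10-dione
Product: 9 (1R,6S)-6-hydroxy-4-isopropyl-1-methylhydrind-4-en-10-one
Conditions: NaBH4, CeCl3·7H2O, MeOH, −78 °C
Reagents that add atoms: none
Why: Luche 1,2-reduction: because C5 is sp2 and the cyclopentene is flat, the C1 methyl is forced axial on the six-membered ring and lies 1,3 to C6, so hydride should enter C6 from the opposite (α) face and give the 6β (6S) allylic alcohol, while the cerium-activated enone carbonyl reacts ahead of the more hindered saturated C10 ketone.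

Step 4
Reactants: 9 (1R,6S)-6-hydroxy-4-isopropyl-1-methylhydrind-4-en-10-one
Product: 10 (1R,4S,5R,6S)-4,5-epoxy-6-hydroxy-4-isopropyl-1-methylhydrindan-10-one
Conditions: VO(acac)2 (cat.), t-BuOOH, CH2Cl2, 0 → 25 °C
Reagents that add atoms: tert-butyl hydroperoxide, CC(C)(C)OO
Why: Vanadium-catalysed hydroxyl-directed epoxidation of an allylic alcohol: oxygen is delivered within the vanadium alkoxide–peroxide complex to the alkene face syn to the 6β-hydroxyl, which places the C4–O bond on the β face (4S, as in the target), the same syn delivery that overrides a neighbouring angular methyl in steroidal allylic alcohols.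

Step 5
Reactants: 10 (1R,4S,5R,6S)-4,5-epoxy-6-hydroxy-4-isopropyl-1-methylhydrindan-10-one
Product: 11 (1R,4S,5S)-4,5-epoxy-4-isopropyl-1-methylhydrindane-6,10-dione
Conditions: Dess–Martin periodinane, pyridine, CH2Cl2, 0 → 25 °C
Reagents that add atoms: none
Why: Dess–Martin oxidation of the secondary alcohol under pyridine buffering gives the α,β-epoxy ketone without touching the epoxide or C10, the C6 centre having served its purpose as director and being reset in step 7.

Step 6
Reactants: 11 (1R,4S,5S)-4,5-epoxy-4-isopropyl-1-methylhydrindane-6,10-dione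
Product: 12 (1R,4S,5R)-4-hydroxy-4-isopropyl-1-methyl-cis-hydrindane-6,10-dione
Conditions: SmI2, THF–MeOH, −90 °C
Reagents that add atoms: none
Why: Reductive opening of an α,β-epoxy ketone by divalent samarium: two single-electron transfers through the C6 ketyl break only the C5–O bond α to the carbonyl, so C4 keeps its oxygen and its 4S configuration, and protonation of the resulting samarium enolate by methanol (delivered from the side of the β-alkoxide) should give the cis-fused β-hydroxy ketone, which is also the more stable ring fusion of an angular-methyl hydrindanone and is therefore reachable by equilibration through the enol if a mixture forms.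

Step 7
Reactants: 12 (1R,4S,5R)-4-hydroxy-4-isopropyl-1-methyl-cis-hydrindane-6,10-dione
Product: 13 (1R,4S,5S,6R)-4,6-dihydroxy-4-isopropyl-1-methyl-cis-hydrindan-10-one
Conditions: Me4NBH(OAc)3, MeCN–AcOH, −30 °C
Reagents that add atoms: none
Why: Evans–Saksena hydroxyl-directed reduction: the acetoxyborohydride bound to the C4 oxygen transfers hydride intramolecularly to the C6 carbonyl from the β face, which is also the open face next to H5, so the 6α (6R) alcohol trans to H5 should form, and the C10 ketone, shielded by quaternary C1 and lacking a hydroxyl in reach, is left.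

Step 8
Reactants: 13 (1R,4S,5S,6R)-4,6-dihydroxy-4-isopropyl-1-methyl-cis-hydrindan-10-one
Product: 15 (1R,4S,5S,6R)-6-(tert-butyldimethylsilyloxy)-4-isopropyl-1-methyl-4-(triethylsilyloxy)-cis-hydrindan-10-one, via mono-TBS ether 14 (not isolated)
Conditions: TBSOTf, 2,6-lutidine, CH2Cl2, −78 °C; then TESOTf, −78 → 25 °C
Reagents that add atoms: tert-butyldimethylsilyl trifluoromethanesulfonate, CC(C)(C)[Si](C)(C)OS(=O)(=O)C(F)(F)F; triethylsilyl trifluoromethanesulfonate, CC[Si](CC)(CC)OS(=O)(=O)C(F)(F)F
Why: Sequential silylation with silyl triflates in one flask: the secondary C6 hydroxyl takes the tert-butyldimethylsilyl group at −78 °C, the hindered tertiary C4 hydroxyl then accepts only the smaller triethylsilyl triflate on warming, and no stereocentre is involved.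

Step 9
Reactants: 15 (1R,4S,5S,6R)-6-(tert-butyldimethylsilyloxy)-4-isopropyl-1-methyl-4-(triethylsilyloxy)-cis-hydrindan-10-one
Product: 16 (1R,4S,5S,6R)-6-(tert-butyldimethylsilyloxy)-4-isopropyl-1,8-dimethyl-4-(triethylsilyloxy)-cis-hydrindan-10-one (C8 epimers)
Conditions: LiN(i-Pr)2 (LDA), THF, −78 °C; then MeI, −78 → 0 °C
Reagents that add atoms: iodomethane, CI
Why: Alkylation of a kinetic lithium enolate: since C1 is quaternary the C10 ketone can be deprotonated only at C8, and methylation there gives the 8-methyl ketone as a mixture of C8 epimers that is of no consequence because C8 becomes sp2 in step 10.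

Step 10
Reactants: 16 (1R,4S,5S,6R)-6-(tert-butyldimethylsilyloxy)-4-isopropyl-1,8-dimethyl-4-(triethylsilyloxy)-cis-hydrindan-10-one (C8 epimers)
Product: 17 (1R,4S,5S,6R)-6-(tert-butyldimethylsilyloxy)-4-isopropyl-1,8-dimethyl-4-(triethylsilyloxy)-10-(trimethylsilyloxy)-cis-hydrind-8(10)-ene
Conditions: TMSOTf, Et3N, CH2Cl2, 0 → 25 °C
Reagents that add atoms: trimethylsilyl trifluoromethanesulfonate, C[Si](C)(C)OS(=O)(=O)C(F)(F)F
Why: Soft enolisation with TMSOTf and Et3N (silyl enol ether formation): the single remaining α-hydrogen is at C8, so the tetrasubstituted C10=C8 trimethylsilyl enol ether is the only possible regioisomer and both C8 epimers converge on it.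

Step 11
Reactants: 17 (1R,4S,5S,6R)-6-(tert-butyldimethylsilyloxy)-4-isopropyl-1,8-dimethyl-4-(triethylsilyloxy)-10-(trimethylsilyloxy)-cis-hydrind-8(10)-ene; 18 diiodomethane
Product: 21 (1R,4S,5S,6R)-6-(tert-butyldimethylsilyloxy)-4-(triethylsilyloxy)-cis-dauc-8-en-10-one (hydroazulenone), via siloxycyclopropane 19 (not isolated), via 8-chloro ketone 20 (not isolated)
Conditions: Et2Zn, CH2I2, toluene, 0 → 25 °C; then FeCl3, pyridine, DMF, 0 → 25 °C; then NaOAc, MeOH, 40 °C
Reagents that add atoms: diiodomethane (18), ICI
Why: The zinc carbenoid EtZnCH2I (Furukawa variant of the Simmons–Smith reaction) transfers methylene to the electron-rich C10=C8 enol ether in a concerted, stereospecific [2+1] addition that closes the cyclopropane and forms C8–C9 and C9–C10. FeCl3 then oxidises the siloxycyclopropane by one electron to an oxygen-centred radical, β-scission of the shared C8–C10 bond enlarges the six-membered ring to the seven-membered C10 ketone (a ring expansion by bond cleavage, not a cyclisation), and the tertiary C8 radical takes chlorine from a second FeCl3. Dehydrochlorination with sodium acetate proceeds through the C9 enolate and can give only the conjugated C8=C9 enone. The closest known reaction type is the Ito–Saegusa ring expansion of fused siloxycyclopropanes to 2-cycloalkenones. No new stereocentre survives: the cyclopropane carbons and the chlorinated C8 are transient, and C1, C4, C5 and C6 are spectators. The step needs regioselective enolisation and fragmentation plus tolerance of the silyl ethers; because C1 carries no hydrogen the enol ether can exist only toward C8, cleavage of the internal bond leads to the more stable tertiary ring-expanded radical, and pyridine buffering in DMF protects the silyl ethers.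

Step 12
Reactants: 21 (1R,4S,5S,6R)-6-(tert-butyldimethylsilyloxy)-4-(triethylsilyloxy)-cis-dauc-8-en-10-one
Product: 22 (1R,4S,5S,6R,10R)-6-(tert-butyldimethylsilyloxy)-4-(triethylsilyloxy)-cis-dauc-8-en-10-ol
Conditions: (S)-2-methyl-CBS-oxazaborolidine (0.3 equiv), BH3·SMe2, THF, −30 °C
Reagents that add atoms: none
Why: Corey–Bakshi–Shibata reduction: the enone should bind to the (S)-oxazaborolidine–borane complex with quaternary C1 as the large and vinylic C9 as the small substituent, so that hydride is delivered to the α face and the (10R) allylic alcohol with the hydroxyl syn to the angular methyl results by 1,2-reduction, catalyst control being chosen because the substrate itself offers methyl on one face of C10 and the five-membered ring on the other.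

Step 13
Reactants: 22 (1R,4S,5S,6R,10R)-6-(tert-butyldimethylsilyloxy)-4-(triethylsilyloxy)-cis-dauc-8-en-10-ol; 23 3-methylbutanoic (isovaleric) anhydride
Product: 24 (1R,4S,5S,6R,10R)-6-(tert-butyldimethylsilyloxy)-4-(triethylsilyloxy)-cis-dauc-8-en-10-yl 3-methylbutanoate
Conditions: DMAP, Et3N, CH2Cl2, 25 °C
Reagents that add atoms: isovaleric anhydride (23), CC(C)CC(=O)OC(=O)CC(C)C
Why: DMAP-catalysed acyl transfer from the anhydride esterifies the hindered allylic alcohol with retention at C10, since the C10–O bond is not broken.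

Step 14
Reactants: 24 (1R,4S,5S,6R,10R)-6-(tert-butyldimethylsilyloxy)-4-(triethylsilyloxy)-cis-dauc-8-en-10-yl 3-methylbutanoate
Product: 25 (1R,4S,5S,6R,10R)-4,6-dihydroxy-cis-dauc-8-en-10-yl 3-methylbutanoate
Conditions: HF·pyridine, pyridine, THF, 0 → 25 °C
Reagents that add atoms: none
Why: Fluoride-mediated desilylation with pyridine-buffered HF·pyridine should remove both the secondary tert-butyldimethylsilyl and the tertiary triethylsilyl ether under conditions too mild to hydrolyse, ionise or shift the allylic isovalerate.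

Step 15
Reactants: 25 (1R,4S,5S,6R,10R)-4,6-dihydroxy-cis-dauc-8-en-10-yl 3-methylbutanoate; 26 4-acetoxybenzoic acid
Product: 27 (1R,4S,5S,6R,10R)-6-(4-acetoxybenzoyloxy)-4-hydroxy-cis-dauc-8-en-10-yl 3-methylbutanoate
Conditions: DCC, DMAP (cat.), CH2Cl2, 25 °C
Reagents that add atoms: 4-acetoxybenzoic acid (26), CC(=O)Oc1ccc(cc1)C(=O)O
Why: Steglich esterification: the carbodiimide-activated acid is transferred by DMAP to the secondary C6 hydroxyl only, the tertiary C4 hydroxyl next to the isopropyl group being inert, and the configuration at C6 is retained.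

Step 16
Reactants: 27 (1R,4S,5S,6R,10R)-6-(4-acetoxybenzoyloxy)-4-hydroxy-cis-dauc-8-en-10-yl 3-methylbutanoate
Product: 28 (1R,4S,5S,6R,10R)-4-hydroxy-6-(4-hydroxybenzoyloxy)-cis-dauc-8-en-10-yl 3-methylbutanoate (target)
Conditions: pyrrolidine, MeCN, 0 → 25 °C
Reagents that add atoms: none
Why: Chemoselective aminolysis of a phenolic acetate: the aryl acetate is far more electrophilic than the alkyl isovalerate and the alkyl benzoate, so pyrrolidine should remove only the acetyl group and release the free phenol of the target.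

Compound list
1 | 7-methyl-1,4-dioxaspiro[4.5]decan-8-one (racemic) | CC1CC2(CCC1=O)OCCO2 | starting material
2 | (R)-1-phenylethylamine | C[C@@H](N)c1ccccc1 | starting material
3 | 4-methylpent-1-en-3-one (isopropyl vinyl ketone) | C=CC(=O)C(C)C | starting material
4 | ketimine of 1 with 2 (not isolated) | CC1CC2(CCC1=N[C@H](C)c1ccccc1)OCCO2 | intermediate
5 | C7-alkylated ketimine with (R)-quaternary carbon (not isolated) | C1C(=N[C@H](C)c3ccccc3)[C@](C)(CCC(=O)C(C)C)CC2(OCCO2)C1 | intermediate
6 | (R)-7-methyl-7-(4-methyl-3-oxopentyl)-1,4-dioxaspiro[4.5]decan-8-one | C1C(=O)[C@](C)(CCC(=O)C(C)C)CC2(OCCO2)C1 | intermediate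
7 | (R)-2-methyl-2-(4-methyl-3-oxopentyl)cyclohexane-1,4-dione (not isolated) | C1C(=O)[C@](C)(CCC(=O)C(C)C)CC(=O)C1 | intermediate
8 | (1R)-4-isopropyl-1-methylhydrind-4-ene-6,10-dione (C4=C5 enone conjugated with C6=O) | C1C(=O)[C@]2(C)CCC(C(C)C)=C2C(=O)C1 | intermediate
9 | (1R,6S)-6-hydroxy-4-isopropyl-1-methylhydrind-4-en-10-one (6-OH β) | C1C(=O)[C@]2(C)CCC(C(C)C)=C2[C@@H](O)C1 | intermediate
10 | (1R,4S,5R,6S)-4,5-epoxy-6-hydroxy-4-isopropyl-1-methylhydrindan-10-one (β-epoxide) | C1C(=O)[C@]2(C)CC[C@@]3(C(C)C)O[C@@]23[C@@H](O)C1 | intermediate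
11 | (1R,4S,5S)-4,5-epoxy-4-isopropyl-1-methylhydrindane-6,10-dione | C1C(=O)[C@]2(C)CC[C@@]3(C(C)C)O[C@@]23C(=O)C1 | intermediate
12 | (1R,4S,5R)-4-hydroxy-4-isopropyl-1-methyl-cis-hydrindane-6,10-dione | C1C(=O)[C@]2(C)CC[C@](O)(C(C)C)[C@@H]2C(=O)C1 | intermediate
13 | (1R,4S,5S,6R)-4,6-dihydroxy-4-isopropyl-1-methyl-cis-hydrindan-10-one | C1C(=O)[C@]2(C)CC[C@](O)(C(C)C)[C@@H]2[C@H](O)C1 | intermediate
14 | 6-O-tert-butyldimethylsilyl ether of 13 (not isolated) | C1C(=O)[C@]2(C)CC[C@](O)(C(C)C)[C@@H]2[C@H](O[Si](C)(C)C(C)(C)C)C1 | intermediate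
15 | (1R,4S,5S,6R)-6-(tert-butyldimethylsilyloxy)-4-isopropyl-1-methyl-4-(triethylsilyloxy)-cis-hydrindan-10-one | C1C(=O)[C@]2(C)CC[C@](O[Si](CC)(CC)CC)(C(C)C)[C@@H]2[C@H](O[Si](C)(C)C(C)(C)C)C1 | intermediate
16 | 8-methyl derivative of 15, mixture of C8 epimers | CC1C(=O)[C@]2(C)CC[C@](O[Si](CC)(CC)CC)(C(C)C)[C@@H]2[C@H](O[Si](C)(C)C(C)(C)C)C1 | intermediate
17 | trimethylsilyl enol ether (C10=C8) of 16, precursor of the key step | CC1=C(O[Si](C)(C)C)[C@]2(C)CC[C@](O[Si](CC)(CC)CC)(C(C)C)[C@@H]2[C@H](O[Si](C)(C)C(C)(C)C)C1 | intermediate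
18 | diiodomethane | ICI | starting material
19 | siloxycyclopropane (C8–C9–C10 three-membered ring, not isolated) | CC12CC1(O[Si](C)(C)C)[C@]3(C)CC[C@](O[Si](CC)(CC)CC)(C(C)C)[C@@H]3[C@H](O[Si](C)(C)C(C)(C)C)C2 | intermediate
20 | 8-chloro-8-methyl seven-membered C10 ketone (not isolated) | CC1(Cl)CC(=O)[C@]2(C)CC[C@](O[Si](CC)(CC)CC)(C(C)C)[C@@H]2[C@H](O[Si](C)(C)C(C)(C)C)C1 | intermediate
21 | (1R,4S,5S,6R)-6-(tert-butyldimethylsilyloxy)-4-(triethylsilyloxy)-cis-dauc-8-en-10-one | CC1=CC(=O)[C@]2(C)CC[C@](O[Si](CC)(CC)CC)(C(C)C)[C@@H]2[C@H](O[Si](C)(C)C(C)(C)C)C1 | intermediate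
22 | (10R)-allylic alcohol of 21 (10-OH β) | CC1=C[C@@H](O)[C@]2(C)CC[C@](O[Si](CC)(CC)CC)(C(C)C)[C@@H]2[C@H](O[Si](C)(C)C(C)(C)C)C1 | intermediate
23 | 3-methylbutanoic (isovaleric) anhydride | CC(C)CC(=O)OC(=O)CC(C)C | starting material
24 | 10-O-isovalerate of 22 | CC1=C[C@@H](OC(=O)CC(C)C)[C@]2(C)CC[C@](O[Si](CC)(CC)CC)(C(C)C)[C@@H]2[C@H](O[Si](C)(C)C(C)(C)C)C1 | intermediate
25 | (1R,4S,5S,6R,10R)-4,6-dihydroxy-cis-dauc-8-en-10-yl 3-methylbutanoate | CC1=C[C@@H](OC(=O)CC(C)C)[C@]2(C)CC[C@](O)(C(C)C)[C@@H]2[C@H](O)C1 | intermediate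
26 | 4-acetoxybenzoic acid | CC(=O)Oc1ccc(cc1)C(=O)O | starting material
27 | 6-O-(4-acetoxybenzoyl) ester of 25 | CC1=C[C@@H](OC(=O)CC(C)C)[C@]2(C)CC[C@](O)(C(C)C)[C@@H]2[C@H](OC(=O)c2ccc(OC(C)=O)cc2)C1 | intermediate
28 | (1R,4S,5S,6R,10R)-4-hydroxy-6-(4-hydroxybenzoyloxy)-cis-dauc-8-en-10-yl 3-methylbutanoate (CNP0086724.1) | CC1=C[C@@H](OC(=O)CC(C)C)[C@]2(C)CC[C@](O)(C(C)C)[C@@H]2[C@H](OC(=O)c2ccc(O)cc2)C1 | target

Total step count: 16. Longest linear sequence: 16 steps (1 to 28).

Steps most likely to fail

Step 11 (ring expansion). Methylene transfer to the congested tetrasubstituted enol ether may be slower than loss of the trimethylsilyl group, and the Lewis-acidic iron salt may strip the silyl ethers or fragment the cyclopropane without regiocontrol. The fallback is the halocarbene variant of the same ring enlargement. Setting out from 17, dibromocarbene (CHBr3, KOt-Bu, pentane, −20 °C) should give the 9,9-dibromo siloxycyclopropane F1. On warming in toluene this opens by the known cyclopropyl-to-allyl cation pathway, with loss of bromide and of the silyl group, to the 9-bromo enone F2. Hydrogenolysis of the vinylic bromide (Pd(PPh3)4, HCO2H, Et3N, DMF, 60 °C) returns to the route at 21.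

Step 12 (C10 reduction). Catalyst and substrate may prefer opposite faces of C10, a mismatched pair, so that facial selectivity erodes or reverses. The fallback uses inversion in place of retention. From 21, reduction under substrate control (NaBH4, CeCl3·7H2O, MeOH, −78 °C) is taken to the 10-epimeric allylic alcohol F3. A Mitsunobu esterification with 3-methylbutanoic acid (PPh3, DIAD, toluene, 0 → 25 °C) then inverts C10 while installing the ester and rejoins the route at 24.

Step 6 (epoxy ketone opening). The samarium enolate may be protonated on the wrong face of C5, and the free β-hydroxy ketone may undergo retro-aldol opening or dehydration when equilibration is attempted. The fallback puts C5 under thermodynamic control on a protected aldol. From 12, including any C5 epimer, the tertiary hydroxyl is silylated first (TESOTf, 2,6-lutidine, CH2Cl2) to the 4-O-triethylsilyl diketone F4. Retro-aldol cleavage is then blocked and C5 can be equilibrated with DBU to the cis-fused ketone. Reduction with LiBH(s-Bu)3 (THF, −78 °C) from the open H5 face gives the 6α-alcohol F5, and TBSOTf with 2,6-lutidine leads back to the route at 15.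

Further compounds
F1 | step 11 | 9,9-dibromo siloxycyclopropane from 17 | CC12C(Br)(Br)C1(O[Si](C)(C)C)[C@]3(C)CC[C@](O[Si](CC)(CC)CC)(C(C)C)[C@@H]3[C@H](O[Si](C)(C)C(C)(C)C)C2
F2 | step 11 | (1R,4S,5S,6R)-9-bromo-6-(tert-butyldimethylsilyloxy)-4-(triethylsilyloxy)-cis-dauc-8-en-10-one | CC1=C(Br)C(=O)[C@]2(C)CC[C@](O[Si](CC)(CC)CC)(C(C)C)[C@@H]2[C@H](O[Si](C)(C)C(C)(C)C)C1
F3 | step 12 | (1R,4S,5S,6R,10S)-6-(tert-butyldimethylsilyloxy)-4-(triethylsilyloxy)-cis-dauc-8-en-10-ol | CC1=C[C@H](O)[C@]2(C)CC[C@](O[Si](CC)(CC)CC)(C(C)C)[C@@H]2[C@H](O[Si](C)(C)C(C)(C)C)C1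
F4 | step 6 | (1R,4S,5R)-4-isopropyl-1-methyl-4-(triethylsilyloxy)-cis-hydrindane-6,10-dione | C1C(=O)[C@]2(C)CC[C@](O[Si](CC)(CC)CC)(C(C)C)[C@@H]2C(=O)C1
F5 | step 6 | (1R,4S,5S,6R)-6-hydroxy-4-isopropyl-1-methyl-4-(triethylsilyloxy)-cis-hydrindan-10-one | C1C(=O)[C@]2(C)CC[C@](O[Si](CC)(CC)CC)(C(C)C)[C@@H]2[C@H](O)C1
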